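**Plan**

1. Retrosynthetic cuts, in order: the two benzoates (O6 and O7 acyl bonds); C2–Cl (from a C2 alcohol by SN2 inversion); the C3=C4 / C2–O pair (Wharton transposition of a C2,C3-epoxy C4-ketone); C5–O (Rubottom oxidation at the α' carbon of a C4 enone); C6–O (oxa-Michael addition to a cyclohexadienone); C1–O (phenol dearomatisation).
2. Enabling feature: C1 is a quaternary ring carbon bearing OH and CH2O, which makes it the para carbon of the p-quinol of 4-hydroxybenzyl alcohol. O6 is cis to O1, so C1, O1, C6 and O6 can be joined through boron into one 1,3,2-dioxaborolane ring.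
3. Forward order: the six-membered ring is the arene ring, dearomatised in step 2. The dioxaborolane is the only ring that is made, closed in step 3 by conjugate addition of a boron-tethered hydroxyl to one of the two enone arms. C5–O, the C2,C3-epoxide, the alkene shift, the chloride and the esters are then placed on the intact carbocycle.
4. Stereochemistry: C1 and C6 come from the chiral amine–thiourea catalyst and the cis-enforcing tether. C5 comes from oxidation of a silyl dienol ether anti to C6–O. C2 comes from hydroxyl-directed epoxidation on the face of the C1 hydroxyl, is carried through the Wharton step, and is then inverted by chloride.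

Key step: step 3

Conventions: the target numbering is used for every intermediate (C1 quaternary carbinol carbon, C2 CHCl, C3=C4, C5 CHOH, C6 CHOBz, C7 exocyclic CH2). β is the ring face that carries the C1 oxygen and α is the opposite face. In this numbering the target is (1R,2R,5S,6R): O1 β, O6 β, O5 α, Cl α.

Assumption on the chemistry: the quinine-derived thiourea of step 3 is taken to select the enone arm that leads to 7. Should the sense of induction be opposite, the quinidine-derived pseudoenantiomer is used with no other change.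

**Route**

Step 1
Reactants: 1 4-hydroxybenzyl alcohol; 2 tert-butyldimethylsilyl chloride
Product: 3 4-{[(tert-butyldimethylsilyl)oxy]methyl}phenol
Conditions: TBSCl (1.05 equiv), imidazole, DMF, 0 °C
Reagents that add atoms: tert-butyldimethylsilyl chloride, CC(C)(C)[Si](C)(C)Cl
Why: Chemoselective O-silylation, in which the primary benzylic hydroxyl should react faster than the phenol with one equivalent of silyl chloride under imidazole catalysis at 0 °C.

Step 2
Reactants: 3 4-{[(tert-butyldimethylsilyl)oxy]methyl}phenol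
Product: 4 4-{[(tert-butyldimethylsilyl)oxy]methyl}-4-hydroxycyclohexa-2,5-dien-1-one
Conditions: PhI(OAc)2 (1.1 equiv), MeCN/H2O (4:1), 0 °C
Reagents that add atoms: water, O
Why: Oxidative dearomatisation of a para-substituted phenol, in which ligand exchange at trivalent iodine is followed by attack of water at the blocked para carbon, should give the achiral p-quinol and create the C1 carbinol.

Step 3
Reactants: 4 4-{[(tert-butyldimethylsilyl)oxy]methyl}-4-hydroxycyclohexa-2,5-dien-1-one; 5 phenylboronic acid
Product: 7 cis-fused dioxaborolane enone (3aR,7aR)-7a-{[(tert-butyldimethylsilyl)oxy]methyl}-2-phenyl-3a,4-dihydro-1,3,2-benzodioxaborol-5(7aH)-one, via boronic acid hemiester 6 (not isolated)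
Conditions: PhB(OH)2 (1.2 equiv), 1-[3,5-bis(trifluoromethyl)phenyl]-3-[(8S,9S)-6'-methoxycinchonan-9-yl]thiourea (10 mol %), 4 Å molecular sieves, toluene, rt
Reagents that add atoms: phenylboronic acid, OB(O)c1ccccc1
Why: Condensation of 5 with the tertiary C1 hydroxyl gives hemiester 6; the quinuclidine nitrogen of the catalyst coordinates boron and raises the nucleophilicity of the remaining B–OH oxygen while the thiourea hydrogen-bonds to the dienone carbonyl, and conjugate addition to C6 followed by protonation at C5 gives 7. The closest known reaction type is the amine–thiourea-catalysed oxa-Michael addition of boronic acid hemiesters of γ-hydroxy enones, and desymmetrisation of p-quinols by a tethered oxa-Michael addition is established for hemiacetal tethers. The dioxaborolane ring closes in the 5-exo-trig mode. C6–O is forced cis to C1–O by the short O–B–O tether, and the configuration at C1 follows from which of the two enantiotopic enone arms the catalyst selects. The step needs enantiotopic-group selectivity, which the chiral amine/hydrogen-bond array of the catalyst should provide, and mono-addition, which is secured because the boron carries only one free hydroxyl after esterification.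

Step 4
Reactants: 7 cis-fused dioxaborolane enone
Product: 8 triisopropylsilyl dienol ether (C4(OTIPS)=C5 and C2=C3; boronate unchanged)
Conditions: TIPSOTf (1.3 equiv), Et3N (2.5 equiv), CH2Cl2, −78 → 0 °C
Reagents that add atoms: triisopropylsilyl trifluoromethanesulfonate, CC(C)[Si](C(C)C)(C(C)C)OS(=O)(=O)C(F)(F)F
Why: Soft enolisation with a silyl triflate and a tertiary amine can only remove a C5 proton because the γ carbon C1 is quaternary, and it avoids a free enolate that could expel the C6 oxygen.

Step 5
Reactants: 8 triisopropylsilyl dienol ether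
Product: 10 C5α-(triisopropylsilyloxy) enone boronate (C5–O trans to C6–O), via silyloxy epoxide 9 (not isolated)
Conditions: dimethyldioxirane (acetone solution, 1.1 equiv), CH2Cl2, −78 → 0 °C; then (+)-10-camphorsulfonic acid (5 mol %), 0 °C
Reagents that add atoms: dimethyldioxirane, CC1(C)OO1
Why: Rubottom oxidation, in which the electrophilic dioxirane should epoxidise the electron-rich C4=C5 enol ether from the convex α face anti to the adjacent C6–O bond while sparing the B–phenyl bond, and acid-induced opening with 1,4-silyl migration gives the α'-silyloxy ketone with C5–O trans to C6–O.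

Step 6
Reactants: 10 C5α-(triisopropylsilyloxy) enone boronate
Product: 11 cis-diol enone (C1β–OH and C6β–OH; C5α–OTIPS)
Conditions: pinacol (5 equiv), CH2Cl2, rt
Reagents that add atoms: none
Why: Boronate transesterification under neutral conditions, driven by excess pinacol toward its more stable tetrasubstituted dioxaborolane, should release the diol without disturbing the β-hydroxy ketone.

Step 7
Reactants: 11 cis-diol enone
Product: 12 C2,C3-β-epoxy ketone diol
Conditions: t-BuOOH (decane, 2 equiv), benzyltrimethylammonium hydroxide (20 mol %, 40% in MeOH), THF, 0 °C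
Reagents that add atoms: tert-butyl hydroperoxide, CC(C)(C)OO
Why: Weitz–Scheffer nucleophilic epoxidation, in which the free C1 hydroxyl (supported by the C6 hydroxyl on the same face) hydrogen-bonds to the incoming peroxide anion and delivers it to C2 on the β face, as is known for 4-hydroxycyclohexenones and p-quinols.

Step 8
Reactants: 12 C2,C3-β-epoxy ketone diol
Product: 13 epoxy ketone acetonide (O1 and O6 bridged by CMe2)
Conditions: 2-methoxypropene (3 equiv), pyridinium p-toluenesulfonate (5 mol %), CH2Cl2, 0 °C → rt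
Reagents that add atoms: 2-methoxypropene, COC(C)=C
Why: Acetonide formation on the only cis-1,2-diol masks the tertiary C1 hydroxyl for the chlorination and marks O6 apart from the silylated O5.

Step 9
Reactants: 13 epoxy ketone acetonide
Product: 16 allylic alcohol (C2β–OH; C3=C4), via epoxy hydrazone 14 (not isolated), via alkenyldiazene 15 (not isolated)
Conditions: N2H4·H2O (3 equiv), AcOH (0.5 equiv), MeOH, 0 °C → rt
Reagents that add atoms: none
Why: Wharton transposition, in which the C4 hydrazone opens the epoxide at C3 to an alkenyldiazene that loses N2, moves the alkene to C3=C4 and leaves the C2–O bond untouched, so C2–OH keeps the β configuration of the epoxide.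

Step 10
Reactants: 16 allylic alcohol
Product: 18 allylic chloride (C2α–Cl), via alkoxyphosphonium chloride 17 (not isolated)
Conditions: PPh3 (1.3 equiv), Cl3CC(O)CCl3 (2 equiv), CH2Cl2, −20 → 0 °C
Reagents that add atoms: hexachloroacetone, O=C(C(Cl)(Cl)Cl)C(Cl)(Cl)Cl
Why: Appel-type chlorination in its variant for allylic alcohols, in which the alkoxyphosphonium chloride ion pair collapses by SN2 at C2 with inversion and little allylic transposition, places chlorine on the α face trans to the C1 oxygen.

Step 11
Reactants: 18 allylic chloride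
Product: 19 triol (1R,2R,5S,6R)-2-chloro-1-(hydroxymethyl)-5-[(triisopropylsilyl)oxy]cyclohex-3-ene-1,6-diol
Conditions: (+)-10-camphorsulfonic acid (20 mol %), MeOH, rt
Reagents that add atoms: none
Why: Acid-catalysed transketalisation and methanolysis should remove the acetonide and the primary TBS ether while the hindered secondary TIPS ether survives, following the graded acid lability of these groups.

Step 12
Reactants: 19 triol; 20 benzoyl chloride
Product: 21 dibenzoate [(1R,2R,5S,6R)-6-(benzoyloxy)-2-chloro-1-hydroxy-5-[(triisopropylsilyl)oxy]cyclohex-3-en-1-yl]methyl benzoate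
Conditions: BzCl (2.5 equiv), pyridine, 4-(dimethylamino)pyridine (10 mol %), CH2Cl2, 0 °C → rt
Reagents that add atoms: benzoyl chloride, O=C(Cl)c1ccccc1
Why: Acylation of the primary C7 and secondary C6 hydroxyls, with the tertiary C1 hydroxyl inert and O5 still silylated, under a base too weak to close the trans-chlorohydrin to an epoxide.

Step 13
Reactants: 21 dibenzoate
Product: 22 target [(1R,2R,5S,6R)-6-(benzoyloxy)-2-chloro-1,5-dihydroxycyclohex-3-en-1-yl]methyl benzoate
Conditions: HF·pyridine, pyridine, THF, 0 °C → rt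
Reagents that add atoms: none
Why: Fluoride-mediated desilylation under buffered acidic conditions should free the C5 hydroxyl without benzoate migration, chloride displacement or epoxide formation.

**Compound list**

1 | 4-hydroxybenzyl alcohol | OCc1ccc(O)cc1 | starting material
2 | tert-butyldimethylsilyl chloride | CC(C)(C)[Si](C)(C)Cl | starting material
3 | 4-{[(tert-butyldimethylsilyl)oxy]methyl}phenol | CC(C)(C)[Si](C)(C)OCc1ccc(O)cc1 | intermediate
4 | 4-{[(tert-butyldimethylsilyl)oxy]methyl}-4-hydroxycyclohexa-2,5-dien-1-one (achiral p-quinol) | CC(C)(C)[Si](C)(C)OCC1(O)C=CC(=O)C=C1 | intermediate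
5 | phenylboronic acid | OB(O)c1ccccc1 | starting material
6 | phenylboronic acid hemiester of 4 (C1–O–B(OH)Ph, achiral) | CC(C)(C)[Si](C)(C)OCC1(OB(O)c2ccccc2)C=CC(=O)C=C1 | intermediate (not isolated)
7 | (3aR,7aR)-7a-{[(tert-butyldimethylsilyl)oxy]methyl}-2-phenyl-3a,4-dihydro-1,3,2-benzodioxaborol-5(7aH)-one (O1 and O6 both β, C5H2, C4 ketone, C2=C3) | CC(C)(C)[Si](C)(C)OC[C@@]12OB(c3ccccc3)O[C@@H]1CC(=O)C=C2 | intermediate
8 | triisopropylsilyl dienol ether of 7 (C4(OTIPS)=C5, C2=C3) | CC(C)(C)[Si](C)(C)OC[C@@]12OB(c3ccccc3)O[C@@H]1C=C(O[Si](C(C)C)(C(C)C)C(C)C)C=C2 | intermediate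
9 | C4,C5-α-epoxide of 8 (silyloxy oxirane, OTIPS on C4) | CC(C)(C)[Si](C)(C)OC[C@@]12OB(c3ccccc3)O[C@@H]1[C@H]4O[C@@]4(O[Si](C(C)C)(C(C)C)C(C)C)C=C2 | intermediate (not isolated)
10 | C5α-(triisopropylsilyloxy) derivative of 7 (O5 α, trans to O6; C4 ketone; C2=C3) | CC(C)(C)[Si](C)(C)OC[C@@]12OB(c3ccccc3)O[C@@H]1[C@@H](O[Si](C(C)C)(C(C)C)C(C)C)C(=O)C=C2 | intermediate
11 | cis-diol enone (C1β–OH, C6β–OH, C5α–OTIPS, C4 ketone, C2=C3, C7–OTBS) | CC(C)(C)[Si](C)(C)OC[C@@]1(O)[C@H](O)[C@@H](O[Si](C(C)C)(C(C)C)C(C)C)C(=O)C=C1 | intermediate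
12 | C2,C3-β-epoxide of 11 (epoxide syn to the C1 hydroxyl) | CC(C)(C)[Si](C)(C)OC[C@@]1(O)[C@H](O)[C@@H](O[Si](C(C)C)(C(C)C)C(C)C)C(=O)[C@@H]2O[C@@H]21 | intermediate
13 | 1,6-O-isopropylidene acetal of 12 | CC(C)(C)[Si](C)(C)OC[C@@]12OC(C)(C)O[C@@H]1[C@@H](O[Si](C(C)C)(C(C)C)C(C)C)C(=O)[C@@H]3O[C@@H]32 | intermediate
14 | C4 hydrazone of 13 | CC(C)(C)[Si](C)(C)OC[C@@]12OC(C)(C)O[C@@H]1[C@@H](O[Si](C(C)C)(C(C)C)C(C)C)C(=NN)[C@@H]3O[C@@H]32 | intermediate (not isolated)
15 | alkenyldiazene (C4–N=NH, C3=C4, C2β–OH) | CC(C)(C)[Si](C)(C)OC[C@@]12OC(C)(C)O[C@@H]1[C@@H](O[Si](C(C)C)(C(C)C)C(C)C)C(N=N)=C[C@@H]2O | intermediate (not isolated)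
16 | allylic alcohol (C2β–OH, C3=C4, C5α–OTIPS, 1,6-acetonide, C7–OTBS) | CC(C)(C)[Si](C)(C)OC[C@@]12OC(C)(C)O[C@@H]1[C@@H](O[Si](C(C)C)(C(C)C)C(C)C)C=C[C@@H]2O | intermediate
17 | C2β-oxytriphenylphosphonium chloride of 16 | CC(C)(C)[Si](C)(C)OC[C@@]12OC(C)(C)O[C@@H]1[C@@H](O[Si](C(C)C)(C(C)C)C(C)C)C=C[C@@H]2O[P+](c3ccccc3)(c3ccccc3)c3ccccc3.[Cl-] | intermediate (not isolated)
18 | allylic chloride (C2α–Cl, otherwise as 16) | CC(C)(C)[Si](C)(C)OC[C@@]12OC(C)(C)O[C@@H]1[C@@H](O[Si](C(C)C)(C(C)C)C(C)C)C=C[C@H]2Cl | intermediate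
19 | (1R,2R,5S,6R)-2-chloro-1-(hydroxymethyl)-5-[(triisopropylsilyl)oxy]cyclohex-3-ene-1,6-diol | OC[C@]1(O)[C@H](Cl)C=C[C@H](O[Si](C(C)C)(C(C)C)C(C)C)[C@H]1O | intermediate
20 | benzoyl chloride | O=C(Cl)c1ccccc1 | starting material
21 | [(1R,2R,5S,6R)-6-(benzoyloxy)-2-chloro-1-hydroxy-5-[(triisopropylsilyl)oxy]cyclohex-3-en-1-yl]methyl benzoate | O=C(OC[C@]1(O)[C@H](Cl)C=C[C@H](O[Si](C(C)C)(C(C)C)C(C)C)[C@H]1OC(=O)c1ccccc1)c1ccccc1 | intermediate
22 | [(1R,2R,5S,6R)-6-(benzoyloxy)-2-chloro-1,5-dihydroxycyclohex-3-en-1-yl]methyl benzoate | O=C(OC[C@]1(O)[C@H](Cl)C=C[C@H](O)[C@H]1OC(=O)c1ccccc1)c1ccccc1 | target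

**Count and risks**

Total step count: 13. Longest linear sequence: 13 steps (1 → 22).

Steps most likely to fail:

Step 3. Hemiester formation at the hindered tertiary hydroxyl may be slow and reversible, so that conversion stalls or the catalyst discriminates the two enantiotopic enone arms poorly. The fallback sets out from 4 and desymmetrises the quinol by a chiral-phosphoric-acid-catalysed acetalisation/oxa-Michael cascade with 4-methoxybenzaldehyde ((R)-3,3'-bis(2,4,6-triisopropylphenyl)-1,1'-binaphthyl-2,2'-diyl hydrogen phosphate, 4 Å molecular sieves, CH2Cl2). The hemiacetal hydroxyl there plays the part of the B–OH group and gives the cis-fused p-methoxybenzylidene acetal enone F1. Brief hydrolysis (AcOH/THF/H2O, 0 °C, conditions a primary TBS ether should survive) releases the cis-diol enone F2. Condensation of F2 with 5 (MgSO4, CH2Cl2) gives 7, where the route is rejoined.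

Step 7. The basic peroxide may cause retro-aldol cleavage or β-elimination of the β-hydroxy ketone, or silyl migration from O5 to O6, and the bulky C5 silyloxy group may erode the hydroxyl-directed facial selectivity. The fallback sets out from 11 and uses no base. The diol is first converted to the enone acetonide F3 (2-methoxypropene, pyridinium p-toluenesulfonate). Luche reduction (NaBH4, CeCl3·7H2O, MeOH, −78 °C) by axial hydride delivery should give the allylic alcohol F4 with the C4 hydroxyl equatorial and β, trans to the C5 silyloxy group. Peracid epoxidation directed by that allylic hydroxyl (mCPBA, NaHCO3, CH2Cl2, 0 °C, Henbest effect) gives the β-epoxy alcohol F5. Oxidation with 1,1,1-triacetoxy-1,1-dihydro-1,2-benziodoxol-3(1H)-one (Dess–Martin periodinane) returns the epoxy ketone 13, where the route is rejoined.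

Step 10. Displacement at C2, which is flanked by the quaternary C1, may be slow, so that chloride attacks C4 with allylic transposition or elimination to a diene takes over. The fallback sets out from 12 and makes the leaving group part of a ring tethered to O1. The C6 hydroxyl is silylated (Et3SiCl, imidazole, DMF) to the triethylsilyl ether F6, and Wharton transposition as in step 9 gives the cis-1,2-diol F7. SOCl2/Et3N gives the cyclic sulfite F8, and RuCl3 (catalytic)/NaIO4 gives the cyclic sulfate F9. LiCl in DMF should open F9 at the secondary allylic C2 with inversion, since the tertiary C1 cannot be attacked, to give the chloro sulfate monoester lithium salt F10. Aqueous H2SO4 (catalytic) in THF hydrolyses the sulfate ester and the triethylsilyl and primary TBS ethers to give triol 19, where the route is rejoined.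

**Further compounds**

F1 | step 3 | cis-fused p-methoxybenzylidene acetal enone (O1 and O6 β, either configuration at the acetal carbon) | CC(C)(C)[Si](C)(C)OC[C@@]12OC(c3ccc(OC)cc3)O[C@@H]1CC(=O)C=C2
F2 | step 3 | cis-diol enone (C1β–OH, C6β–OH, C5H2, C4 ketone, C2=C3) | CC(C)(C)[Si](C)(C)OC[C@@]1(O)[C@H](O)CC(=O)C=C1
F3 | step 7 | enone acetonide (1,6-O-isopropylidene, C5α–OTIPS, C4 ketone, C2=C3) | CC(C)(C)[Si](C)(C)OC[C@@]12OC(C)(C)O[C@@H]1[C@@H](O[Si](C(C)C)(C(C)C)C(C)C)C(=O)C=C2
F4 | step 7 | allylic alcohol (C4β–OH, C2=C3, otherwise as F3) | CC(C)(C)[Si](C)(C)OC[C@@]12OC(C)(C)O[C@@H]1[C@@H](O[Si](C(C)C)(C(C)C)C(C)C)[C@H](O)C=C2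
F5 | step 7 | C2,C3-β-epoxy alcohol (C4β–OH) | CC(C)(C)[Si](C)(C)OC[C@@]12OC(C)(C)O[C@@H]1[C@@H](O[Si](C(C)C)(C(C)C)C(C)C)[C@H](O)[C@@H]3O[C@@H]32
F6 | step 10 | C6 triethylsilyl ether of 12 | CC(C)(C)[Si](C)(C)OC[C@@]1(O)[C@H](O[Si](CC)(CC)CC)[C@@H](O[Si](C(C)C)(C(C)C)C(C)C)C(=O)[C@@H]2O[C@@H]21
F7 | step 10 | cis-1,2-diol (C1β–OH, C2β–OH, C3=C4, C6β–OSiEt3, C5α–OTIPS) | CC(C)(C)[Si](C)(C)OC[C@@]1(O)[C@H](O[Si](CC)(CC)CC)[C@@H](O[Si](C(C)C)(C(C)C)C(C)C)C=C[C@@H]1O
F8 | step 10 | cyclic sulfite of F7 across O1 and O2 | CC(C)(C)[Si](C)(C)OC[C@@]12OS(=O)O[C@H]2C=C[C@H](O[Si](C(C)C)(C(C)C)C(C)C)[C@H]1O[Si](CC)(CC)CC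
F9 | step 10 | cyclic sulfate of F7 across O1 and O2 | CC(C)(C)[Si](C)(C)OC[C@@]12OS(=O)(=O)O[C@H]2C=C[C@H](O[Si](C(C)C)(C(C)C)C(C)C)[C@H]1O[Si](CC)(CC)CC
F10 | step 10 | C2α-chloro C1-sulfate monoester lithium salt | CC(C)(C)[Si](C)(C)OC[C@]1(OS(=O)(=O)[O-])[C@H](Cl)C=C[C@H](O[Si](C(C)C)(C(C)C)C(C)C)[C@H]1O[Si](CC)(CC)CC.[Li+]
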